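**Retrosynthetic overview**
1. Target 17 ⇐ tetra-O-benzyl biflavanone 16 by removal of the four benzyl groups (last step, no stereocentre touched).
2. 16 ⇐ C3–C3'' bond between two intact (2R)-flavanone halves: 3-bromoflavanone 8 (fragment 1, the di-O-methyl half) + silyl enol ether 15 (fragment 2). This is the new radical–polar crossover heterocoupling; it sets C3 and C3'' trans to the C2 and C2'' aryl groups already present.
3. 8 ⇐ 7 ⇐ flavanone 6, and 15 ⇐ flavanone 14, by enol silylation (and α-bromination for fragment 1).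
4. 6 ⇐ chromone 4 + boronic acid 5, and 14 ⇐ chromone 12 + boronic acid 13: Rh-catalysed asymmetric 1,4-addition sets C2 and C2''.
5. Ring order: ring A is bought (acetophenones 1 and 9), ring C of each half is closed as a chromone (2 → 4, 10 → 12), ring B is then attached, and the two finished halves are joined last.

Assumption: the SMILES is read as the (2R,3S,2''R,3''S) isomer (both halves 2,3-trans, same absolute sense; unprimed locants = di-O-methyl half, doubly primed = free-phenol half), and compounds 1, 5, 9 and 13 are taken as commercial.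

**Route**

Step 1
Reactants: 1 1-(2,6-dihydroxy-4-methoxyphenyl)ethan-1-one
Product: 2 1-[2-(benzyloxy)-6-hydroxy-4-methoxyphenyl]ethan-1-one
Conditions: BnBr (1.05 equiv), K2CO3 (1.1 equiv), acetone, reflux
Reagents that add atoms: benzyl bromide, BrCc1ccccc1
Why: Williamson ether synthesis in which the first phenol is alkylated and the remaining one, locked in a hydrogen bond to the ketone, is left free for the later ring closure; no stereocentre.

Step 2
Reactants: 2 1-[2-(benzyloxy)-6-hydroxy-4-methoxyphenyl]ethan-1-one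
Product: 4 5-(benzyloxy)-7-methoxy-4H-chromen-4-one, via enaminone 3 (not isolated)
Conditions: Me2NCH(OMe)2 (3 equiv), toluene, 100 °C; evaporate; then conc. HCl, CH2Cl2, 40 °C
Reagents that add atoms: N,N-dimethylformamide dimethyl acetal, COC(OC)N(C)C
Why: Enaminone route to chromones, in which the methyl ketone condenses with the amide acetal and acid then drives conjugate addition of the free phenol and loss of dimethylamine to close ring C; no stereocentre.

Step 3
Reactants: 4 5-(benzyloxy)-7-methoxy-4H-chromen-4-one; 5 (4-methoxyphenyl)boronic acid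
Product: 6 (2R)-5-(benzyloxy)-7-methoxy-2-(4-methoxyphenyl)-2,3-dihydro-4H-chromen-4-one
Conditions: [Rh(OH)(cod)]2 (2.5 mol%), (R)-MeO-F12-BIPHEP [(R)-2,2'-bis[bis(3,4,5-trifluorophenyl)phosphino]-6,6'-dimethoxy-1,1'-biphenyl] (6 mol%), 5 (2.0 equiv), toluene/H2O (10:1), 20 °C
Reagents that add atoms: none
Why: Rh-catalysed asymmetric 1,4-addition (Hayashi–Miyaura reaction) in which the aryl–rhodium species carrying the (R)-bisphosphine adds the aryl group to one enantioface of C2 of the chromone enone and sets (2R) (sense assigned by analogy with cyclic enones and checked by chiral HPLC), while the near-neutral medium avoids retro-oxa-Michael racemisation.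

Step 4
Reactants: 6 (2R)-5-(benzyloxy)-7-methoxy-2-(4-methoxyphenyl)-2,3-dihydro-4H-chromen-4-one
Product: 7 (2R)-5-(benzyloxy)-7-methoxy-2-(4-methoxyphenyl)-4-[(trimethylsilyl)oxy]-2H-chromene
Conditions: TMSOTf (1.3 equiv), Et3N (2.0 equiv), CH2Cl2, 0 °C; pentane, filtration, used crude
Reagents that add atoms: trimethylsilyl trifluoromethanesulfonate, C[Si](C)(C)OS(=O)(=O)C(F)(F)F
Why: Soft enolisation (silyl triflate with amine base) gives the only possible enol ether, towards C3, without a free enolate, so the ring-opening that would racemise C2 does not occur.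

Step 5
Reactants: 7 (2R)-5-(benzyloxy)-7-methoxy-2-(4-methoxyphenyl)-4-[(trimethylsilyl)oxy]-2H-chromene
Product: 8 (2S,3S)-5-(benzyloxy)-3-bromo-7-methoxy-2-(4-methoxyphenyl)-2,3-dihydro-4H-chromen-4-one
Conditions: NBS (1.05 equiv), THF, −78 to −40 °C; then H2O; kept cold and used promptly
Reagents that add atoms: N-bromosuccinimide, O=C1CCC(=O)N1Br
Why: Electrophilic α-bromination of the silyl enol ether, which outruns bromination of the electron-rich arenes at −78 °C and places bromine anti to the C2 aryl group (2,3-trans); the C3 configuration is erased in step 10, and C2 is untouched (its descriptor changes from R to S only because bromine raises the CIP rank of C3).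

Step 6
Reactants: 9 1-(2,4,6-trihydroxyphenyl)ethan-1-one
Product: 10 1-[2,4-bis(benzyloxy)-6-hydroxyphenyl]ethan-1-one
Conditions: BnBr (2.1 equiv), K2CO3 (2.2 equiv), DMF, 20 °C
Reagents that add atoms: benzyl bromide, BrCc1ccccc1
Why: Williamson ether synthesis that alkylates the para phenol and one ortho phenol, the last ortho phenol being protected by its hydrogen bond to the ketone; no stereocentre.

Step 7
Reactants: 10 1-[2,4-bis(benzyloxy)-6-hydroxyphenyl]ethan-1-one
Product: 12 5,7-bis(benzyloxy)-4H-chromen-4-one, via enaminone 11 (not isolated)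
Conditions: Me2NCH(OMe)2 (3 equiv), toluene, 100 °C; evaporate; then conc. HCl, CH2Cl2, 40 °C
Reagents that add atoms: N,N-dimethylformamide dimethyl acetal, COC(OC)N(C)C
Why: Same enaminone route to chromones as in step 2, closing ring C of fragment 2 by acid-promoted conjugate addition of the phenol and loss of dimethylamine; no stereocentre.

Step 8
Reactants: 12 5,7-bis(benzyloxy)-4H-chromen-4-one; 13 [4-(benzyloxy)phenyl]boronic acid
Product: 14 (2R)-5,7-bis(benzyloxy)-2-[4-(benzyloxy)phenyl]-2,3-dihydro-4H-chromen-4-one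
Conditions: [Rh(OH)(cod)]2 (2.5 mol%), (R)-MeO-F12-BIPHEP (6 mol%), 13 (2.0 equiv), toluene/H2O (10:1), 20 °C
Reagents that add atoms: none
Why: Rh-catalysed asymmetric 1,4-addition (Hayashi–Miyaura reaction) with the same (R)-ligand as in step 3, so the aryl group is delivered to the same enantioface and C2'' is set as (2R).

Step 9
Reactants: 14 (2R)-5,7-bis(benzyloxy)-2-[4-(benzyloxy)phenyl]-2,3-dihydro-4H-chromen-4-one
Product: 15 (2R)-5,7-bis(benzyloxy)-2-[4-(benzyloxy)phenyl]-4-[(trimethylsilyl)oxy]-2H-chromene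
Conditions: TMSOTf (1.3 equiv), Et3N (2.0 equiv), CH2Cl2, 0 °C; pentane, filtration, used crude
Reagents that add atoms: trimethylsilyl trifluoromethanesulfonate, C[Si](C)(C)OS(=O)(=O)C(F)(F)F
Why: Soft enolisation as in step 4, giving the nucleophilic coupling partner without a free enolate and therefore without ring-opening or loss of the C2'' configuration.

Step 10
Reactants: 8 (2S,3S)-5-(benzyloxy)-3-bromo-7-methoxy-2-(4-methoxyphenyl)-2,3-dihydro-4H-chromen-4-one; 15 (2R)-5,7-bis(benzyloxy)-2-[4-(benzyloxy)phenyl]-4-[(trimethylsilyl)oxy]-2H-chromene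
Product: 16 (2R,3S)-5-(benzyloxy)-3-[(2R,3S)-5,7-bis(benzyloxy)-2-[4-(benzyloxy)phenyl]-4-oxo-3,4-dihydro-2H-chromen-3-yl]-7-methoxy-2-(4-methoxyphenyl)-2,3-dihydro-4H-chromen-4-one
Conditions: fac-Ir(ppy)3 (ppy = 2-phenylpyridinato, 1 mol%), 15 (2.0 equiv), 2,6-lutidine (1.5 equiv), MeCN/CH2Cl2 (2:1, 0.3 M), 450 nm LEDs, 0 °C, Ar; then H2O
Reagents that add atoms: none
Why: Proposed new method: a radical–polar crossover C3–C3'' heterocoupling of two flavanone halves, in which photoexcited fac-Ir(ppy)3 (excited trivalent iridium) transfers an electron into the C–Br bond of 8 to give the planar C3 α-keto radical, this electrophilic radical adds to the electron-rich C3'' of silyl enol ether 15, and the resulting α-silyloxy benzylic radical is oxidised by tetravalent iridium (or carries a chain by reducing 8) to a silyloxocarbenium ion that gives up its silyl group to bromide and unveils the second ketone; each partner is attacked on the face anti to its own C2 aryl group, so substrate control gives the 2,3-trans and 2'',3''-trans (3S,3''S) isomer, which is also the all-equatorial thermodynamic one; the closest known reaction type is the photoredox or Et3B-initiated coupling of simple α-bromo ketones with silyl enol ethers to 1,4-diketones, not yet shown for flavanones, for two secondary cyclic partners, or as a doubly diastereoselective fragment union.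

Step 11
Reactants: 16 (2R,3S)-5-(benzyloxy)-3-[(2R,3S)-5,7-bis(benzyloxy)-2-[4-(benzyloxy)phenyl]-4-oxo-3,4-dihydro-2H-chromen-3-yl]-7-methoxy-2-(4-methoxyphenyl)-2,3-dihydro-4H-chromen-4-one
Product: 17 (2R,3S)-3-[(2R,3S)-5,7-dihydroxy-2-(4-hydroxyphenyl)-4-oxo-3,4-dihydro-2H-chromen-3-yl]-5-hydroxy-7-methoxy-2-(4-methoxyphenyl)-2,3-dihydro-4H-chromen-4-one
Conditions: H2 (1 atm), Pd/C (10 wt%), EtOAc/MeOH (1:1), 20 °C
Reagents that add atoms: none
Why: Catalytic hydrogenolysis cleaves the four aryl benzyl ethers under neutral conditions, so neither enolisation at C3/C3'' nor opening of ring C can disturb the four stereocentres, and the two methyl ethers are inert.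

**Compound list**
1 | 1-(2,6-dihydroxy-4-methoxyphenyl)ethan-1-one | CC(=O)c1c(O)cc(OC)cc1O | starting material
2 | 1-[2-(benzyloxy)-6-hydroxy-4-methoxyphenyl]ethan-1-one | CC(=O)c1c(O)cc(OC)cc1OCc1ccccc1 | intermediate
3 | (E)-1-[2-(benzyloxy)-6-hydroxy-4-methoxyphenyl]-3-(dimethylamino)prop-2-en-1-one | CN(C)/C=C/C(=O)c1c(O)cc(OC)cc1OCc1ccccc1 | intermediate
4 | 5-(benzyloxy)-7-methoxy-4H-chromen-4-one | O=c1ccoc2cc(OC)cc(OCc3ccccc3)c12 | intermediate
5 | (4-methoxyphenyl)boronic acid | COc1ccc(B(O)O)cc1 | starting material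
6 | (2R)-5-(benzyloxy)-7-methoxy-2-(4-methoxyphenyl)-2,3-dihydro-4H-chromen-4-one | COc1ccc([C@@H]2Oc3cc(OC)cc(OCc4ccccc4)c3C(=O)C2)cc1 | intermediate
7 | (2R)-5-(benzyloxy)-7-methoxy-2-(4-methoxyphenyl)-4-[(trimethylsilyl)oxy]-2H-chromene | COc1ccc([C@@H]2Oc3cc(OC)cc(OCc4ccccc4)c3C(O[Si](C)(C)C)=C2)cc1 | intermediate
8 | (2S,3S)-5-(benzyloxy)-3-bromo-7-methoxy-2-(4-methoxyphenyl)-2,3-dihydro-4H-chromen-4-one (2,3-trans) | COc1ccc([C@@H]2Oc3cc(OC)cc(OCc4ccccc4)c3C(=O)[C@H]2Br)cc1 | intermediate
9 | 1-(2,4,6-trihydroxyphenyl)ethan-1-one | CC(=O)c1c(O)cc(O)cc1O | starting material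
10 | 1-[2,4-bis(benzyloxy)-6-hydroxyphenyl]ethan-1-one | CC(=O)c1c(O)cc(OCc2ccccc2)cc1OCc1ccccc1 | intermediate
11 | (E)-1-[2,4-bis(benzyloxy)-6-hydroxyphenyl]-3-(dimethylamino)prop-2-en-1-one | CN(C)/C=C/C(=O)c1c(O)cc(OCc2ccccc2)cc1OCc1ccccc1 | intermediate
12 | 5,7-bis(benzyloxy)-4H-chromen-4-one | O=c1ccoc2cc(OCc3ccccc3)cc(OCc3ccccc3)c12 | intermediate
13 | [4-(benzyloxy)phenyl]boronic acid | OB(O)c1ccc(OCc2ccccc2)cc1 | starting material
14 | (2R)-5,7-bis(benzyloxy)-2-[4-(benzyloxy)phenyl]-2,3-dihydro-4H-chromen-4-one | O=C1C[C@H](c2ccc(OCc3ccccc3)cc2)Oc2cc(OCc3ccccc3)cc(OCc3ccccc3)c21 | intermediate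
15 | (2R)-5,7-bis(benzyloxy)-2-[4-(benzyloxy)phenyl]-4-[(trimethylsilyl)oxy]-2H-chromene | C[Si](C)(C)OC1=C[C@H](c2ccc(OCc3ccccc3)cc2)Oc2cc(OCc3ccccc3)cc(OCc3ccccc3)c21 | intermediate
16 | (2R,3S)-5-(benzyloxy)-3-[(2R,3S)-5,7-bis(benzyloxy)-2-[4-(benzyloxy)phenyl]-4-oxo-3,4-dihydro-2H-chromen-3-yl]-7-methoxy-2-(4-methoxyphenyl)-2,3-dihydro-4H-chromen-4-one | COc1ccc([C@@H]2Oc3cc(OC)cc(OCc4ccccc4)c3C(=O)[C@H]2[C@@H]2C(=O)c3c(OCc4ccccc4)cc(OCc4ccccc4)cc3O[C@H]2c2ccc(OCc3ccccc3)cc2)cc1 | intermediate
17 | (2R,3S)-3-[(2R,3S)-5,7-dihydroxy-2-(4-hydroxyphenyl)-4-oxo-3,4-dihydro-2H-chromen-3-yl]-5-hydroxy-7-methoxy-2-(4-methoxyphenyl)-2,3-dihydro-4H-chromen-4-one (CNP0279849.2) | COc1ccc([C@@H]2Oc3cc(OC)cc(O)c3C(=O)[C@H]2[C@@H]2C(=O)c3c(O)cc(O)cc3O[C@H]2c2ccc(O)cc2)cc1 | target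

**Step count**
Total: 11 steps. Longest linear sequence: 7 steps (steps 1–5, then 10 and 11); the fragment 2 branch is 4 steps (6–9).

**Three steps most likely to fail**

Step 10 (the proposed new coupling). The C3 radical of 8 could fragment its β C2–O bond (ring-opening to a chalcone, which would cost the C2 configuration), 8 could lose HBr to the flavone, or some 2,3-cis isomer could form. High concentration, excess 15 and 0 °C favour the bimolecular trapping, and minor cis isomers can be epimerised at C3/C3'' alone by brief mild acid (enolisation without touching C2). The fallback uses known chemistry, the silicon-tethered oxidative heterocoupling of ketone enolates. It sets out from 6 and 14 (bypassing 7, 8 and 15) and comes back at 16. Flavanone 14 is added to i-Pr2Si(OTf)2 (1.0 equiv) and Et3N in CH2Cl2 at −78 °C, then 6 and more Et3N are added (−78 to 0 °C) to give the unsymmetrical bis-enol ether {[(2R)-5-(benzyloxy)-7-methoxy-2-(4-methoxyphenyl)-2H-chromen-4-yl]oxy}{[(2R)-5,7-bis(benzyloxy)-2-[4-(benzyloxy)phenyl]-2H-chromen-4-yl]oxy}di(propan-2-yl)silane F1. Oxidation with (NH4)2Ce(NO3)6 (tetravalent cerium, 2.2 equiv) and NaHCO3 in MeCN/EtCN at −30 °C joins C3 to C3'' within the tether, so only the cross-product can form, again anti to both aryl groups; loss of the silicon tether on work-up gives 16.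

Step 3 (asymmetric 1,4-addition to a chromone with a peri benzyloxy group; step 8 is the same reaction on a close relative and stands or falls with it). Conversion or ee may be low, or the sense of induction may be opposite to the one assigned. A modest ee is tolerable, because joining two enriched halves turns the minor enantiomers mainly into separable diastereomers of 16. The fallback replaces asymmetric catalysis by ring closure and resolution. It sets out from 2 and comes back at 6. Claisen–Schmidt condensation of 2 with 4-methoxybenzaldehyde (KOH, EtOH, 20 °C) gives the chalcone (E)-1-[2-(benzyloxy)-6-hydroxy-4-methoxyphenyl]-3-(4-methoxyphenyl)prop-2-en-1-one F2. NaOAc in refluxing EtOH closes ring C by oxa-Michael addition to the racemic flavanone, a 1:1 mixture of 6 and its enantiomer (2S)-5-(benzyloxy)-7-methoxy-2-(4-methoxyphenyl)-2,3-dihydro-4H-chromen-4-one F3. Preparative chromatography on a chiral stationary phase (amylose tris(3,5-dimethylphenylcarbamate), supercritical CO2/MeOH) delivers 6, and F3 is recycled by re-equilibration through F2 under the NaOAc conditions.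

Step 11 (global hydrogenolysis). The two C2–O bonds are benzylic ethers activated by para-oxygenated aryl groups and could be cleaved, the aryl ketones could be reduced, and 16 may be poorly soluble. The fallback replaces hydrogenation by Lewis-acid dealkylation. It sets out from 16 and comes back at 17 in one operation: BCl3 (8 equiv) with pentamethylbenzene (12 equiv) as benzyl-cation scavenger in CH2Cl2 at −78 °C, then MeOH quench. The methyl ethers survive at this temperature, and the fallback makes no new compound (none F0).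

Further compounds
F1 | step 10 | {[(2R)-5-(benzyloxy)-7-methoxy-2-(4-methoxyphenyl)-2H-chromen-4-yl]oxy}{[(2R)-5,7-bis(benzyloxy)-2-[4-(benzyloxy)phenyl]-2H-chromen-4-yl]oxy}di(propan-2-yl)silane | COc1ccc([C@@H]2Oc3cc(OC)cc(OCc4ccccc4)c3C(O[Si](C(C)C)(C(C)C)OC3=C[C@H](c4ccc(OCc5ccccc5)cc4)Oc4cc(OCc5ccccc5)cc(OCc5ccccc5)c43)=C2)cc1
F2 | step 3 | (E)-1-[2-(benzyloxy)-6-hydroxy-4-methoxyphenyl]-3-(4-methoxyphenyl)prop-2-en-1-one | COc1ccc(/C=C/C(=O)c2c(O)cc(OC)cc2OCc2ccccc2)cc1
F3 | step 3 | (2S)-5-(benzyloxy)-7-methoxy-2-(4-methoxyphenyl)-2,3-dihydro-4H-chromen-4-one | COc1ccc([C@H]2Oc3cc(OC)cc(OCc4ccccc4)c3C(=O)C2)cc1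
F0 | step 11 | none | none
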